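**Remarks on the chemistry (assumptions).** The target is taken as the constitution drawn by its SMILES: an achiral pentaphenyl tetraether with twelve hydroxyls and no stereocentre. Compounds 1, 2, 9, 13 and 14 are assumed to be purchasable. Rings are lettered A (2,4,6-trihydroxyphenoxy end) to E (3,4,5-trihydroxyphenyl end). Ring A carries its ether oxygen on C1; rings B–E are numbered from the carbon (C1) whose oxygen points towards ring A. "C–E aryloxy" stands for the 4-[3,5-dimethoxy-4-(3,4,5-trimethoxyphenoxy)phenoxy]-3,5-dimethoxyphenoxy group, i.e. phenol 8 without its hydroxyl hydrogen.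

## The problem

The target is a linear chain of five oxygenated benzene rings joined by four diaryl ether bridges and carrying twelve free phenolic hydroxyls. It has no stereocentre, so nothing has to be controlled or relayed stereochemically. All four bridges have the same shape: the oxygen joins an unhindered C1 (hydrogen on both neighbours) to a carbon flanked by two oxygen substituents (C1 of ring A, C4 of rings B, C and D). Each ether bond is therefore crowded and electron-rich on one side, which is where classical diaryl ether couplings are slowest. A second difficulty is regiochemical: every ring is 1,3,5- or 1,2,3,5-oxygenated, and it must be unambiguous which oxygens are bridges and which are hydroxyls. The free dodecaphenol is easily oxidised in air, especially as its phenolates, and will not tolerate oxidants, hot base or prolonged chromatography. The hydroxyls must therefore stay masked until the last step, and the unmasking must leave the four Ar–O–Ar bonds intact. The feature that invites a ring synthesis is ring B. Its C3 and C5 hydroxyls stand 1,3 to each other with the ring C ether oxygen on C4 between them, which is the pattern of an acetoacetate bearing an oxygen substituent on its central carbon. C1 (ring A oxygen) and C6 (hydrogen) form a two-carbon unit that an aryloxy alkyne can supply, with an ester on the second carbon that later leaves as CO2.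

## Retrosynthesis

**Unmasking (24 from 23).** Only the ten O–CH3 bonds of 23 are cut. Methyl ethers are chosen because they survive every reagent class the route needs: organolithium and amide bases, copper catalysis, peracid, hot hydroxide and silylating agents. Benzyl ethers would allow a gentler hydrogenolysis, but would require benzylated analogues of 1, 2 and 13, none of which can be bought. The forward reaction must cleave ten aryl methyl ethers completely without touching a diaryl ether.

**Traceless ester (23 from 21).** The C6–H bond of ring B is traced back to a C6–CO2CH3 bond. The ester is what makes the alkyne partner electrophilic and fixes its orientation in the ring-forming step. Its removal should be easy, because the derived acid 22 is a 2,4-dihydroxy-6-aryloxybenzoic acid that loses CO2 on ipso-protonation. The forward step must saponify a di-ortho-substituted benzoate.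

**Ring B (21 from 12 and 18, the key disconnection).** The C1–C2 and C5–C6 bonds of ring B are cut, giving the C2–C5 diene 12 and the C1–C6 ynoate 18.
- Against cutting the ether bonds of ring B: either bridge leads back to a hindered diaryl ether coupling on a tetrameric substrate.
- Against building ring C or D the same way: the ynol ether would have to come from a flanked phenol that is itself an oligomer.
- Against building ring A or E: only one bridge would be created.
- For ring B: both partners derive from accessible phenols (8 and 13), and a three-ring and a one-ring fragment are joined convergently. Both ring B ether oxygens are already in place, one on an sp3 carbon and one on an sp carbon, before the ring exists.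
- Demand on the forward reaction: one orientation only. The CH2 terminus of 12 must bond to the aryloxy-bearing carbon of 18.

**Diene (12 from 11, 10, and 8 plus 9).** The bond between the ring C oxygen and the future C4 of ring B is cut. It is made by SN2 displacement at the chlorinated carbon of 9 by the unhindered phenol 8, so the flanked side of this bridge is never formed on an arene. Enol silylation (11) and then γ-deprotonation and silylation give 12. The precursor 8 has three rings and a single free hydroxyl.

**Ynoate (18 from 15, and 13 plus 14).** The bond between the ring A oxygen and the future C1 of ring B is cut. The flanked phenol 13 adds to the two-carbon unit of 14 by elimination–addition, where a small linear electrophile tolerates the two ortho methoxy groups. Dichlorovinyl ether 15 then gives the lithium acetylide 17, which is carboxylated with a chloroformate. Everything here is one ring and two steps.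

**Rings C and D (8 from 6, 5 and 3, and from 1 plus twice 2).** The O–C4 bonds of rings C and D are cut at the hindered carbon. The electrophile 2 carries a para formyl group that activates its crowded C–Br bond for copper-catalysed coupling with an unhindered, electron-rich phenol. The formyl group then becomes the next phenolic oxygen by Dakin oxidation. One building block thus serves both rings at two steps per ring. The same cycle could in principle be run two rounds further, and on paper that would be shorter. The ring synthesis takes over for rings A and B because it is convergent and avoids two more hindered couplings on ever larger substrates. The linear option is held in reserve.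

## Roads not taken

**Alternative 1:** The cut is in ring A, at the bond between the carbinol carbon and the methylene next to the ketone of cyclohexanone A1 (C1–C6 in hexose numbering), and it leads back to 2-deoxy-D-glucose A4.
- Forward key step: the four-ring phenol A3 would be attached to C4 of a protected glycoside by Mitsunobu inversion, and C6 turned into the exocyclic enol ether A2. PdCl2 in aqueous dioxane would then bring about the Ferrier carbocyclization: hydroxypalladation by divalent palladium, hemiketal opening, and intramolecular aldol closure to A1.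
- Merits: the reaction type is robust on 6-deoxyhex-5-enopyranosides. The sugar dictates the 1,2,3,5-oxygen pattern. The flanked ether oxygen is set by SN2 at sp3 carbon, the same tactic as in the chosen plan.
- Weak points: only a terminal ring and one bridge are made. A3 already contains four rings and three hindered bridges. A1 is still a deprotection, two carbinol oxidations and an enolisation away from an arene, on a β-oxygenated ketone prone to elimination. The Mitsunobu reaction of a secondary sugar hydroxyl with a bulky phenol competes with elimination. The stereocentres bought from the chiral pool are discarded.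
- Comparison: in precedent for the key step this road is stronger than the chosen one. The chosen plan sets against it that its ring-forming step creates an internal ring with two bridges and joins two fragments. Alternative 1 spends about eight sugar steps to make a ring that is available for purchase as phenol 13.

**Alternative 2:** All four bridges are cut at once between oxygen and C1 of rings B–E by formally inserting a carbonyl group. The precursor is the depside A6, a chain of four aryl ester links from phenol 13 through three 4-acyloxy-3,5-dimethoxybenzoyl units to a 3,4,5-trimethoxybenzoyl cap.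
- Forward key step: Ni(cod)2 with 3,4-bis(dicyclohexylphosphino)thiophene would insert zerovalent nickel into each C(acyl)–O bond, lose CO, and reductively eliminate the diaryl ether. This would give the dodeca-O-methyl ether A5 in one operation; demethylation would finish.
- Merits: esterification of flanked phenols is easy, the building blocks are commodity chemicals, the regiochemistry is fixed by construction, and the whole synthesis might need about eight steps.
- Weak points: decarbonylative etherification is established mainly for electron-poor acyl groups such as azine carboxylates. Here each acyl group is an electron-rich trialkoxybenzoyl and each leaving group a crowded 2,6-dimethoxyphenoxide, so oxidative addition and C–O reductive elimination are both disfavoured. The event must succeed four times in one molecule, and partial conversion gives ester/ether hybrids that are hard to separate. Four equivalents of CO bind the zerovalent nickel. Nickel with electron-rich phosphines at high temperature can also cut aryl–OCH3 bonds, of which there are twelve.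
- Comparison: in step count and convergence this road is clearly better. The chosen plan sets against it that none of its steps must work four times in one flask, and that its key step rests on a polarity match built into the two partners and not on a catalyst working outside its demonstrated substrate range.

**Alternative 3:** The cut is in ring E, which would be grown on the ring D oxygen by Dötz benzannulation.
- Forward key step: the flanked hydroxyl of the four-ring phenol A9 would be converted into the pentacarbonylchromium aryloxy(2-ethoxyvinyl)carbene complex A8. Reaction with ethoxyacetylene A10 and one CO ligand would form C1–C6, C5–C4 and C4–C3 of ring E and release, in air, phenol A7 with its free hydroxyl on C4 of ring E.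
- Merits: it shares the logic of the chosen plan, with the oxygen in place before the ring exists. Benzannulation of alkoxy(vinyl)carbene complexes is a well-studied arene synthesis, and its mechanism places the new hydroxyl para to the carbene oxygen. In that respect the constitution of the product is less in doubt than the orientation of the cycloaddition in the chosen plan.
- Weak points: only a terminal ring and one bridge are made, and A9 still needs three hindered bridges. Aryloxy carbene complexes are far more electrophilic and labile than alkoxy ones, and loading a doubly flanked phenol onto chromium is unfavourable. Electron-rich alkynes such as A10 tend towards simple insertion or cyclobutenone formation, and their insertion regiochemistry is governed by electronics, so the 3,5-placement of the ethoxy groups is not assured. Stoichiometric chromium is used late in the route.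
- Comparison: both key steps are untested on their substrates. The chosen plan is convergent (three rings plus one), forms two bridges in its ring-forming sequence, and needs no stoichiometric metal. Alternative 3 would offer a differentiated ring E hydroxyl, which this target does not need.

Key step: step 10

## Route

Step 1
Reactants: 1 3,4,5-trimethoxyphenol; 2 4-bromo-3,5-dimethoxybenzaldehyde
Product: 3 3,5-dimethoxy-4-(3,4,5-trimethoxyphenoxy)benzaldehyde
Conditions: CuI (10 mol %), picolinic acid (20 mol %), K3PO4, DMSO, 100 °C, Ar
Reagents that add atoms: none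
Why: Ullmann-type C–O coupling under catalysis by monovalent copper with a picolinate ligand, a system suited to ortho-disubstituted partners; the phenoxide of 1 is unhindered and electron-rich and the para formyl group activates the crowded C–Br bond of 2. The aldehyde has no α-hydrogen and should tolerate the phosphate base.

Step 2
Reactants: 3 3,5-dimethoxy-4-(3,4,5-trimethoxyphenoxy)benzaldehyde
Product: 5 3,5-dimethoxy-4-(3,4,5-trimethoxyphenoxy)phenol, via aryl formate 4 (not isolated)
Conditions: mCPBA, CH2Cl2, 0 °C to rt; aqueous NaHCO3/Na2S2O3 wash; then K2CO3 (0.2 equiv), MeOH, rt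
Reagents that add atoms: mCPBA (3-chloroperoxybenzoic acid), OOC(=O)c1cccc(Cl)c1
Why: Dakin oxidation in its peracid (Baeyer–Villiger) form: in the Criegee intermediate the trioxygenated aryl group migrates in preference to hydrogen, as in the conversion of 3,4,5-trimethoxybenzaldehyde into 1. Carbonate-catalysed methanolysis of the formate releases the phenol.

Step 3
Reactants: 5 3,5-dimethoxy-4-(3,4,5-trimethoxyphenoxy)phenol; 2 4-bromo-3,5-dimethoxybenzaldehyde
Product: 6 4-[3,5-dimethoxy-4-(3,4,5-trimethoxyphenoxy)phenoxy]-3,5-dimethoxybenzaldehyde
Conditions: CuI (10 mol %), picolinic acid (20 mol %), K3PO4, DMSO, 100 °C, Ar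
Reagents that add atoms: none
Why: Same Ullmann-type coupling as step 1; the hydroxyl of 5 sits in the same unhindered 3,5-dimethoxy-4-oxyphenol environment as that of 1, so the nucleophile should behave alike.

Step 4
Reactants: 6 4-[3,5-dimethoxy-4-(3,4,5-trimethoxyphenoxy)phenoxy]-3,5-dimethoxybenzaldehyde
Product: 8 4-[3,5-dimethoxy-4-(3,4,5-trimethoxyphenoxy)phenoxy]-3,5-dimethoxyphenol, via aryl formate 7 (not isolated)
Conditions: mCPBA, CH2Cl2, 0 °C to rt; aqueous NaHCO3/Na2S2O3 wash; then K2CO3 (0.2 equiv), MeOH, rt
Reagents that add atoms: mCPBA (3-chloroperoxybenzoic acid), OOC(=O)c1cccc(Cl)c1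
Why: Same Dakin oxidation as step 2; the migrating ring again carries three oxygen donors, and the remote rings should not be attacked by the peracid at this temperature.

Step 5
Reactants: 8 4-[3,5-dimethoxy-4-(3,4,5-trimethoxyphenoxy)phenoxy]-3,5-dimethoxyphenol; 9 methyl 2-chloro-3-oxobutanoate
Product: 10 methyl 2-(C–E aryloxy)-3-oxobutanoate (racemic, enolisable)
Conditions: K2CO3, acetone, reflux
Reagents that add atoms: none
Why: Williamson-type SN2 displacement of the doubly activated secondary chloride by an unhindered phenoxide, the usual entry to 2-aryloxy-3-oxobutanoates. The new stereocentre is left racemic because it becomes sp2 in the next step.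

Step 6
Reactants: 10 methyl 2-(C–E aryloxy)-3-oxobutanoate
Product: 11 methyl 2-(C–E aryloxy)-3-(trimethylsilyloxy)but-2-enoate (E/Z mixture)
Conditions: TMSCl, Et3N, toluene, rt; filtration under Ar
Reagents that add atoms: chlorotrimethylsilane, C[Si](C)(C)Cl
Why: Silyl enol ether formation by soft enolisation of a β-ketoester, the standard first stage for 2-substituted acetoacetates; the double-bond geometry is irrelevant for what follows.

Step 7
Reactants: 11 methyl 2-(C–E aryloxy)-3-(trimethylsilyloxy)but-2-enoate
Product: 12 2-(C–E aryloxy)-1-methoxy-1,3-bis(trimethylsilyloxy)buta-1,3-diene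
Conditions: LiN(iPr)2, THF, −78 °C; then TMSCl, −78 °C to rt; removal of LiCl under Ar, used crude
Reagents that add atoms: chlorotrimethylsilane, C[Si](C)(C)Cl
Why: Kinetic γ-deprotonation of the vinylogous ester and O-silylation of the dienolate, the established second stage of the synthesis of 1-alkoxy-1,3-bis(silyloxy)dienes. The aryloxy group on the central carbon has no acidic hydrogen and should not interfere.

Step 8
Reactants: 13 2,4,6-trimethoxyphenol; 14 trichloroethylene
Product: 15 (E)-2-(1,2-dichlorovinyloxy)-1,3,5-trimethoxybenzene
Conditions: K2CO3, DMF, 70 °C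
Reagents that add atoms: none
Why: Elimination–addition: base converts 14 into dichloroacetylene, to which the phenoxide adds anti, giving the (E)-dichlorovinyl ether. The small linear electrophile tolerates the two flanking methoxy groups.

Step 9
Reactants: 15 (E)-2-(1,2-dichlorovinyloxy)-1,3,5-trimethoxybenzene
Product: 18 methyl 3-(2,4,6-trimethoxyphenoxy)prop-2-ynoate, via chloroalkynyl ether 16 (not isolated), via lithium aryloxyacetylide 17 (not isolated)
Conditions: n-BuLi (2.2 equiv), THF, −78 to −40 °C; then ClCO2Me, −78 to 0 °C
Reagents that add atoms: methyl chloroformate, COC(=O)Cl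
Why: Standard ynol ether synthesis from dichlorovinyl ethers: dehydrochlorination, chlorine–lithium exchange, and C-acylation of the acetylide by the chloroformate. Keeping the mixture at or below −40 °C should prevent lithiation of the ring between the methoxy groups.

Step 10
Reactants: 12 2-(C–E aryloxy)-1-methoxy-1,3-bis(trimethylsilyloxy)buta-1,3-diene; 18 methyl 3-(2,4,6-trimethoxyphenoxy)prop-2-ynoate
Product: 21 methyl 3-(C–E aryloxy)-2,4-dihydroxy-6-(2,4,6-trimethoxyphenoxy)benzoate, via cyclohexa-1,4-diene cycloadduct 19 (not isolated), via bis(trimethylsilyl) ether 20 (not isolated)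
Conditions: 18 (2.5 equiv), toluene, 100 °C, sealed tube, Ar; then 1 M HCl, THF, rt
Reagents that add atoms: none
Why: Proposed new method: the closest known reaction type is the Diels–Alder addition of 1-alkoxy-1,3-bis(silyloxy)buta-1,3-dienes to acetylenic esters followed by loss of alcohol to give resorcinol esters; new are the aryloxy group on the alkyne carbon and the aryloxy group on the central carbon of the diene. The HOMO of 12 should have its largest coefficient at the CH2 terminus, which is pushed by three oxygen donors, and the LUMO of 18 at the aryloxy-bearing carbon β to the ester, so an asynchronous [4+2] cycloaddition of normal electron demand should form C1–C2 ahead of C5–C6 and give cyclohexa-1,4-diene 19. Ring B is thus closed by [4+2] cycloaddition; in the stepwise limit this is a vinylogous Mukaiyama–Michael addition followed by 6-exo-trig attack of the α-carbon on the ketene-acetal-derived C5. The mixed ketal carbon C5 of 19, formed as a racemate, then loses methanol across the ring with a C2 hydrogen (1,4-elimination) to give the aromatic bis-silyl ether 20, dilute HCl removes both silyl groups, and no stereocentre remains. The selectivity needed is orientational: only the pairing of C2 with C1 places the two ether oxygens para (the reverse pairing would place them meta), and it is secured because the nucleophilic terminus of the diene and the Michael position of the ynoate are each fixed by their substituents and reinforce each other. Thermal conditions without Lewis acid are chosen so that no free allenoate forms that could expel 2,4,6-trimethoxyphenoxide, and the inexpensive 18 is used in excess because 12 is the valuable partner.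

Step 11
Reactants: 21 methyl 3-(C–E aryloxy)-2,4-dihydroxy-6-(2,4,6-trimethoxyphenoxy)benzoate
Product: 23 2-(C–E aryloxy)-5-(2,4,6-trimethoxyphenoxy)benzene-1,3-diol, via benzoic acid 22 (not isolated)
Conditions: KOH, DMSO/H2O, 90 °C, Ar; then 2 M HCl to pH 1, 60 °C
Reagents that add atoms: none
Why: Saponification of a hindered salicylate-type ester followed by protodecarboxylation: the 2,4-dihydroxy-6-aryloxybenzoic acid is protonated at the ipso carbon and loses CO2 on gentle warming, as phloroglucinolcarboxylic acids do. Methyl and diaryl ethers are stable to hot hydroxide, and argon protects the resorcinolate from air.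

Step 12
Reactants: 23 2-(C–E aryloxy)-5-(2,4,6-trimethoxyphenoxy)benzene-1,3-diol
Product: 24 2-[3,5-dihydroxy-4-[3,5-dihydroxy-4-[3,5-dihydroxy-4-(3,4,5-trihydroxyphenoxy)phenoxy]phenoxy]phenoxy]benzene-1,3,5-triol (target)
Conditions: BBr3 (excess), CH2Cl2, −78 °C to rt, Ar; then ice water; Sephadex LH-20 under Ar
Reagents that add atoms: none
Why: Lewis-acid ether cleavage: BBr3 coordinates each methoxy oxygen and bromide removes the methyl group by SN2, while diaryl ether C–O bonds are inert to this reagent. Hydrolysis of the aryl borates frees the twelve hydroxyls.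

## Compound list

1 | 3,4,5-trimethoxyphenol | COc1cc(O)cc(OC)c1OC | starting material
2 | 4-bromo-3,5-dimethoxybenzaldehyde | COc1cc(C=O)cc(OC)c1Br | starting material
3 | 3,5-dimethoxy-4-(3,4,5-trimethoxyphenoxy)benzaldehyde | COc1cc(C=O)cc(OC)c1Oc1cc(OC)c(OC)c(OC)c1 | intermediate
4 | 3,5-dimethoxy-4-(3,4,5-trimethoxyphenoxy)phenyl formate | COc1cc(OC=O)cc(OC)c1Oc1cc(OC)c(OC)c(OC)c1 | intermediate
5 | 3,5-dimethoxy-4-(3,4,5-trimethoxyphenoxy)phenol | COc1cc(O)cc(OC)c1Oc1cc(OC)c(OC)c(OC)c1 | intermediate
6 | 4-[3,5-dimethoxy-4-(3,4,5-trimethoxyphenoxy)phenoxy]-3,5-dimethoxybenzaldehyde | COc1cc(C=O)cc(OC)c1Oc1cc(OC)c(Oc2cc(OC)c(OC)c(OC)c2)c(OC)c1 | intermediate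
7 | 4-[3,5-dimethoxy-4-(3,4,5-trimethoxyphenoxy)phenoxy]-3,5-dimethoxyphenyl formate | COc1cc(OC=O)cc(OC)c1Oc1cc(OC)c(Oc2cc(OC)c(OC)c(OC)c2)c(OC)c1 | intermediate
8 | 4-[3,5-dimethoxy-4-(3,4,5-trimethoxyphenoxy)phenoxy]-3,5-dimethoxyphenol (ring C–E phenol) | COc1cc(O)cc(OC)c1Oc1cc(OC)c(Oc2cc(OC)c(OC)c(OC)c2)c(OC)c1 | intermediate
9 | methyl 2-chloro-3-oxobutanoate | COC(=O)C(Cl)C(C)=O | starting material
10 | methyl 2-(C–E aryloxy)-3-oxobutanoate (racemic) | COC(=O)C(Oc1cc(OC)c(Oc2cc(OC)c(Oc3cc(OC)c(OC)c(OC)c3)c(OC)c2)c(OC)c1)C(C)=O | intermediate
11 | methyl 2-(C–E aryloxy)-3-(trimethylsilyloxy)but-2-enoate (E/Z mixture) | COC(=O)C(Oc1cc(OC)c(Oc2cc(OC)c(Oc3cc(OC)c(OC)c(OC)c3)c(OC)c2)c(OC)c1)=C(C)O[Si](C)(C)C | intermediate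
12 | 2-(C–E aryloxy)-1-methoxy-1,3-bis(trimethylsilyloxy)buta-1,3-diene | C=C(O[Si](C)(C)C)C(Oc1cc(OC)c(Oc2cc(OC)c(Oc3cc(OC)c(OC)c(OC)c3)c(OC)c2)c(OC)c1)=C(OC)O[Si](C)(C)C | intermediate
13 | 2,4,6-trimethoxyphenol | COc1cc(OC)c(O)c(OC)c1 | starting material
14 | trichloroethylene | ClC=C(Cl)Cl | starting material
15 | (E)-2-(1,2-dichlorovinyloxy)-1,3,5-trimethoxybenzene | COc1cc(OC)c(O/C(Cl)=C\Cl)c(OC)c1 | intermediate
16 | 2-(chloroethynyloxy)-1,3,5-trimethoxybenzene | COc1cc(OC)c(OC#CCl)c(OC)c1 | intermediate
17 | lithium (2,4,6-trimethoxyphenoxy)acetylide | [Li]C#COc1c(OC)cc(OC)cc1OC | intermediate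
18 | methyl 3-(2,4,6-trimethoxyphenoxy)prop-2-ynoate | COC(=O)C#COc1c(OC)cc(OC)cc1OC | intermediate
19 | methyl 5-(C–E aryloxy)-6-methoxy-2-(2,4,6-trimethoxyphenoxy)-4,6-bis(trimethylsilyloxy)cyclohexa-1,4-diene-1-carboxylate (racemic at C6) | COC(=O)C1=C(Oc2c(OC)cc(OC)cc2OC)CC(O[Si](C)(C)C)=C(Oc2cc(OC)c(Oc3cc(OC)c(Oc4cc(OC)c(OC)c(OC)c4)c(OC)c3)c(OC)c2)C1(OC)O[Si](C)(C)C | intermediate
20 | methyl 3-(C–E aryloxy)-6-(2,4,6-trimethoxyphenoxy)-2,4-bis(trimethylsilyloxy)benzoate | COC(=O)c1c(O[Si](C)(C)C)c(Oc2cc(OC)c(Oc3cc(OC)c(Oc4cc(OC)c(OC)c(OC)c4)c(OC)c3)c(OC)c2)c(O[Si](C)(C)C)cc1Oc1c(OC)cc(OC)cc1OC | intermediate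
21 | methyl 3-(C–E aryloxy)-2,4-dihydroxy-6-(2,4,6-trimethoxyphenoxy)benzoate | COC(=O)c1c(O)c(Oc2cc(OC)c(Oc3cc(OC)c(Oc4cc(OC)c(OC)c(OC)c4)c(OC)c3)c(OC)c2)c(O)cc1Oc1c(OC)cc(OC)cc1OC | intermediate
22 | 3-(C–E aryloxy)-2,4-dihydroxy-6-(2,4,6-trimethoxyphenoxy)benzoic acid | OC(=O)c1c(O)c(Oc2cc(OC)c(Oc3cc(OC)c(Oc4cc(OC)c(OC)c(OC)c4)c(OC)c3)c(OC)c2)c(O)cc1Oc1c(OC)cc(OC)cc1OC | intermediate
23 | 2-(C–E aryloxy)-5-(2,4,6-trimethoxyphenoxy)benzene-1,3-diol | COc1cc(OC)c(Oc2cc(O)c(Oc3cc(OC)c(Oc4cc(OC)c(Oc5cc(OC)c(OC)c(OC)c5)c(OC)c4)c(OC)c3)c(O)c2)c(OC)c1 | intermediate
24 | 2-[3,5-dihydroxy-4-[3,5-dihydroxy-4-[3,5-dihydroxy-4-(3,4,5-trihydroxyphenoxy)phenoxy]phenoxy]phenoxy]benzene-1,3,5-triol (CNP0308003.0) | Oc1cc(O)c(Oc2cc(O)c(Oc3cc(O)c(Oc4cc(O)c(Oc5cc(O)c(O)c(O)c5)c(O)c4)c(O)c3)c(O)c2)c(O)c1 | target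

## Step count and risk

Total: 12 steps. Longest linear sequence: 10 steps (steps 1–7 and 10–12). The ynoate branch (steps 8 and 9) joins at step 10.

**Step 10 (key step, proposed new method).**
- What may go wrong: donation from the aryloxy oxygen may lower the dienophilicity of 18 so far that cycloaddition loses out to thermal silyl migration or hydrolysis of the diene. The orientation may partly reverse. A stepwise ionic course may end in addition–elimination, with loss of the ring A phenoxide instead of ring closure. A [2+2] addition at the ketene acetal double bond may also compete.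
- Fallback (known chemistry only): set out from 8 and run the coupling/Dakin cycle of steps 1–4 twice more. Coupling of 8 with 2 gives the four-ring aldehyde F1. Peracid gives the four-ring formate F2, and methanolysis gives the four-ring phenol F3. A second coupling with 2 gives the five-ring aldehyde F4. Oxidation gives the five-ring formate F5 and then the five-ring phenol F6, whose ring A already carries a free C4 hydroxyl. BBr3 then cleaves the eleven methyl ethers, and the fallback rejoins the route at 24. The price is the loss of convergence and two further hindered couplings.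

**Step 3 (and, by the same argument, step 1).**
- What may go wrong: slow oxidative addition or ligand exchange at the di-ortho-methoxy C–Br carbon, so that reductive debromination of the aldehyde and oxidative consumption of the phenol take over.
- Fallback: reverse the polarity of the coupling. Set out from 5 and convert it with Tf2O/pyridine into the aryl triflate F7. Miyaura borylation (B2pin2, Pd(dppf)Cl2, KOAc) gives the pinacol boronate F8. Chan–Lam coupling with 4-hydroxy-3,5-dimethoxybenzaldehyde (Cu(OAc)2, pyridine, B(OH)3, MeCN, air) returns to 6. For step 1 the corresponding boronic acid can be bought.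

**Step 7.**
- What may go wrong: incomplete γ-deprotonation or partial C-silylation, and hydrolysis of the diene during isolation, since a compound of this size cannot be distilled.
- Fallback: set out from 10 and go directly to 12 by soft enolisation with excess TMSOTf/Et3N in Et2O at 0 °C. No amide base and no cryogenic step are needed, the ammonium triflate separates as a second phase, and the diene is carried into step 10 in the same flask after solvent exchange.

**Step 5.**
- What may go wrong: carbonate deprotonates the chloro ketoester and slows the substitution, while the phenoxide attacks a carbonyl group instead (acyl transfer or retro-Claisen cleavage).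
- Fallback: set out from 8 and reach 10 by Rh2(OAc)4-catalysed O–H insertion of the carbenoid from methyl 2-diazo-3-oxobutanoate in CH2Cl2. This is a neutral reaction with a different bond-forming mechanism.

**Step 12.**
- What may go wrong: incomplete cleavage of the methoxy groups that flank the bridges, where neighbouring aryl borates crowd the reagent, and oxidative darkening of the free dodecaphenol during isolation.
- Fallback: set out from 23, treat with BBr3 as before, and acetylate the crude product (Ac2O, pyridine) to the dodecaacetate F9. This is stable to air and silica and can be separated from partially methylated material. Acid-catalysed methanolysis (HCl in MeOH, Ar) then returns to 24 without exposing phenolates to air.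

## Further compounds

F1 | step 10 | 4-[4-[3,5-dimethoxy-4-(3,4,5-trimethoxyphenoxy)phenoxy]-3,5-dimethoxyphenoxy]-3,5-dimethoxybenzaldehyde (four-ring aldehyde) | COc1cc(C=O)cc(OC)c1Oc1cc(OC)c(Oc2cc(OC)c(Oc3cc(OC)c(OC)c(OC)c3)c(OC)c2)c(OC)c1
F2 | step 10 | formate of the four-ring phenol | COc1cc(OC=O)cc(OC)c1Oc1cc(OC)c(Oc2cc(OC)c(Oc3cc(OC)c(OC)c(OC)c3)c(OC)c2)c(OC)c1
F3 | step 10 | four-ring (ring B–E) phenol, all other oxygens methylated | COc1cc(O)cc(OC)c1Oc1cc(OC)c(Oc2cc(OC)c(Oc3cc(OC)c(OC)c(OC)c3)c(OC)c2)c(OC)c1
F4 | step 10 | five-ring aldehyde with formyl group on C4 of ring A | COc1cc(C=O)cc(OC)c1Oc1cc(OC)c(Oc2cc(OC)c(Oc3cc(OC)c(Oc4cc(OC)c(OC)c(OC)c4)c(OC)c3)c(OC)c2)c(OC)c1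
F5 | step 10 | formate of the five-ring phenol | COc1cc(OC=O)cc(OC)c1Oc1cc(OC)c(Oc2cc(OC)c(Oc3cc(OC)c(Oc4cc(OC)c(OC)c(OC)c4)c(OC)c3)c(OC)c2)c(OC)c1
F6 | step 10 | five-ring phenol with free C4 hydroxyl on ring A (undeca-O-methyl ether of the target) | COc1cc(O)cc(OC)c1Oc1cc(OC)c(Oc2cc(OC)c(Oc3cc(OC)c(Oc4cc(OC)c(OC)c(OC)c4)c(OC)c3)c(OC)c2)c(OC)c1
F7 | step 3 | 3,5-dimethoxy-4-(3,4,5-trimethoxyphenoxy)phenyl trifluoromethanesulfonate | COc1cc(OS(=O)(=O)C(F)(F)F)cc(OC)c1Oc1cc(OC)c(OC)c(OC)c1
F8 | step 3 | 2-[3,5-dimethoxy-4-(3,4,5-trimethoxyphenoxy)phenyl]-4,4,5,5-tetramethyl-1,3,2-dioxaborolane | COc1cc(B2OC(C)(C)C(C)(C)O2)cc(OC)c1Oc1cc(OC)c(OC)c(OC)c1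
F0 | step 7 | none | none
F0 | step 5 | none | none
F9 | step 12 | dodeca-O-acetate of the target | CC(=O)Oc1cc(OC(C)=O)c(Oc2cc(OC(C)=O)c(Oc3cc(OC(C)=O)c(Oc4cc(OC(C)=O)c(Oc5cc(OC(C)=O)c(OC(C)=O)c(OC(C)=O)c5)c(OC(C)=O)c4)c(OC(C)=O)c3)c(OC(C)=O)c2)c(OC(C)=O)c1
A1 | alternative 1 | 2-(ring B–E aryloxy)-5-hydroxy-3-(4-methoxybenzyloxy)cyclohexanone (2,3-cis from the sugar, carbinol epimers) | O=C1[C@@H]([C@@H](CC(O)C1)OCc6ccc(OC)cc6)Oc2cc(OC)c(Oc3cc(OC)c(Oc4cc(OC)c(Oc5cc(OC)c(OC)c(OC)c5)c(OC)c4)c(OC)c3)c(OC)c2
A2 | alternative 1 | methyl 4-O-(ring B–E aryl)-2,6-dideoxy-3-O-(4-methoxybenzyl)hex-5-enopyranoside (C3 as in 2-deoxy-D-glucose, C4 inverted, anomeric methoxy trans to both) | CO[C@@H]1C[C@@H](OCc2ccc(OC)cc2)[C@@H](Oc2cc(OC)c(Oc3cc(OC)c(Oc4cc(OC)c(Oc5cc(OC)c(OC)c(OC)c5)c(OC)c4)c(OC)c3)c(OC)c2)C(=C)O1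
A3 | alternative 1 | four-ring (ring B–E) phenol, all other oxygens methylated | COc1cc(O)cc(OC)c1Oc1cc(OC)c(Oc2cc(OC)c(Oc3cc(OC)c(OC)c(OC)c3)c(OC)c2)c(OC)c1
A4 | alternative 1 | 2-deoxy-D-glucose (open-chain form) | C(C=O)[C@H]([C@@H]([C@@H](CO)O)O)O
A5 | alternative 2 | dodeca-O-methyl ether of the target | COc1cc(OC)c(Oc2cc(OC)c(Oc3cc(OC)c(Oc4cc(OC)c(Oc5cc(OC)c(OC)c(OC)c5)c(OC)c4)c(OC)c3)c(OC)c2)c(OC)c1
A6 | alternative 2 | 2,4,6-trimethoxyphenyl ester of the tris(4-acyloxy-3,5-dimethoxybenzoyl) chain capped by 3,4,5-trimethoxybenzoyl (depside tetraester) | COc1cc(OC)c(OC(=O)c2cc(OC)c(OC(=O)c3cc(OC)c(OC(=O)c4cc(OC)c(OC(=O)c5cc(OC)c(OC)c(OC)c5)c(OC)c4)c(OC)c3)c(OC)c2)c(OC)c1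
A7 | alternative 3 | five-ring product with free C4 hydroxyl on ring E, ethyl ethers on rings B–E, methyl ethers on ring A | CCOc5cc(Oc4c(OCC)cc(Oc3c(OCC)cc(Oc2c(OCC)cc(Oc1c(OC)cc(OC)cc1OC)cc2OCC)cc3OCC)cc4OCC)cc(OCC)c5O
A8 | alternative 3 | pentacarbonylchromium [aryloxy(2-ethoxyvinyl)carbene] complex on the ring D oxygen | CCOC=CC(Oc1c(OCC)cc(Oc2c(OCC)cc(Oc3c(OCC)cc(Oc4c(OC)cc(OC)cc4OC)cc3OCC)cc2OCC)cc1OCC)=[Cr](=C=O)(=C=O)(=C=O)(=C=O)=C=O
A9 | alternative 3 | four-ring (ring A–D) phenol with free C4 hydroxyl on ring D | CCOc1cc(Oc2c(OCC)cc(Oc3c(OCC)cc(Oc4c(OC)cc(OC)cc4OC)cc3OCC)cc2OCC)cc(OCC)c1O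
A10 | alternative 3 | ethoxyacetylene | CCOC#C
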